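The readings are calculated on assumed constants, and the scatter is random.

Green reads 19.4 % of L at 0.500 h against amber's 16.1 %, more, but green differs from amber in both its G and its loading of Q, so the two effects must be pulled apart before the flask can be judged.

| flask | G | Q | remark |
|---|---|---|---|
| blue | 0.13 M | 0.65 mol% | run made earlier |
| amber | 0.30 M | 0.65 mol% | run made earlier |
| green | 0.20 M | 0.98 mol% | run made earlier |
| flask | 0.20 M | 0.65 mol% |  |

- blue (time / h: L / %): 0.333: 8.9; 0.667: 15.6; 1.50: 35.5; 4.00: 71.3
- amber (time / h: L / %): 0.500: 16.1; 1.33: 41.0; 2.50: 65.2; 4.00: 85.0
- green (time / h: L / %): 0.500: 19.4; 1.33: 45.9; 2.50: 71.3; 4.00: 89.6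

(each reading ± 0.5 percentage points)

* apparent order in Q when 20 % of the G are converted (percent change of the rate of making L for one percent more Q charged)



We start with the ledger for G, the limiting reagent. In green at 0.500 h, 19.4 % of the charge is booked as L. If each catalyst holds one G, at most 0.98 mol% sits on it, and the rest of the 80.6 % not yet L is free, so the books close. We therefore count everything not yet L as G.

Dividing the elapsed time by the logarithm of charged over remaining G gives a reading of 2.32 h for green: this is the lifetime of G, averaged over the time elapsed. The same ledger reads 3.93 h for blue at 0.667 h and 2.85 h for amber at 0.500 h.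

Blue and amber share the flask's loading and bracket its 0.20 M, so logarithmic interpolation in cG gives the flask a lifetime of 3.33 h. Green has the flask's cG at 1.51 times the loading, so our own estimate of the order in Q is 0.882. We hold it loosely, given a scatter of 0.5 percentage points on readings this small.

The forecast says 0.77, lower than ours, and adds “Sub-first order suggests partial catalyst dimerisation”.

    G + Q → X (k = 0.650 /M/s)
    X → Q + L (k = 0.0200 /s)
    Q ⇌ E (K = 9.20, k = 9.70 × 10⁻⁶ /s)
    2 Q ⇌ Z, settled at all times (K = 9700 /M)

The simulation gives 0.77, as forecast. At 0.400 h the flask had 60.9 % of its catalyst as X and 28.4 % as Z, a form outside the working round. The flask reached 20 % conversion at 0.691 h, so its lifetime of G, averaged over that time, is 3.10 h. Against green's reading of 2.32 h, that is a ratio of 1.34 for 1.51 times the loading, an average order across that step in loading of 0.704.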